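Ring A is assembled, not functionalised: its C1–C6 and C3–C4 bonds are formed together in a [3+3] benzannulation that joins the two α-carbons of an aryloxyacetone (C1–C2–C3, C2 the carbonyl) to the two formyl carbons of 2-bromomalonaldehyde (C4–C5–C6). The step exploits the pattern C1–OAr, C2–OH, C5–Br of ring A, whose para-bromine sits on the central carbon of a symmetrical three-carbon unit, so the ether oxygen, the hydroxyl and the C5 bromine are all delivered with the ring. Its precursor is 1-(2,3,5-tribromo-6-methoxyphenoxy)propan-2-one, which already carries the complete, O-methylated ring B; bromination at C3 and demethylation then finish the target.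

Key step: step 5

Remark on the chemistry: C1–C6 are the ring A carbons (C1 bears the ether oxygen, C2 the hydroxyl); the oxygen that ends as the ring B hydroxyl is methylated while it is still the only hydroxyl, so the two ring B oxygens never have to be told apart, and the target has no stereocentre.

Step 1
Reactants: 1 3,5-dibromo-2-hydroxybenzaldehyde
Product: 2 3,5-dibromo-2-methoxybenzaldehyde
Conditions: MeI, K2CO3, DMF, rt
Reagents that add atoms: iodomethane, CI
Why: Williamson O-methylation of the acidic salicylaldehyde hydroxyl fixes the methyl group on the oxygen that ends as the ring B hydroxyl before a second oxygen is present, so no choice between two phenols arises.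

Step 2
Reactants: 2 3,5-dibromo-2-methoxybenzaldehyde
Product: 4 3,5-dibromo-2-methoxyphenol, via aryl formate 3 (not isolated)
Conditions: mCPBA, CH2Cl2, rt to 40 °C; then KOH, MeOH/H2O, rt; aq. HCl
Reagents that add atoms: 3-chloroperoxybenzoic acid (mCPBA), OOC(=O)c1cccc(Cl)c1
Why: Baeyer–Villiger oxidation of an ortho-alkoxybenzaldehyde should proceed by migration of the oxygen-substituted aryl group to formate 3, which base hydrolyses, so the new hydroxyl stands next to the methoxy group where the ether oxygen of ring B is needed.

Step 3
Reactants: 4 3,5-dibromo-2-methoxyphenol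
Product: 5 2,3,5-tribromo-6-methoxyphenol
Conditions: NBS (1.0 equiv), iPr2NH (10 mol %), CH2Cl2, 0 °C
Reagents that add atoms: N-bromosuccinimide, O=C1CCC(=O)N1Br
Why: Amine-mediated electrophilic aromatic bromination should deliver bromine ortho to the free hydroxyl through a hydrogen-bonded N-bromoamine, while the only other activated site, the para carbon, is screened by its two flanking bromines.

Step 4
Reactants: 5 2,3,5-tribromo-6-methoxyphenol; 6 chloroacetone
Product: 7 1-(2,3,5-tribromo-6-methoxyphenoxy)propan-2-one
Conditions: K2CO3, KI (cat.), acetone, reflux
Reagents that add atoms: none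
Why: Williamson ether synthesis in which the hindered, weakly basic phenoxide of 5 only has to displace halide from a highly reactive α-haloketone, helped by Finkelstein exchange with iodide, while nothing else in ring B responds to carbonate.

Step 5
Reactants: 7 1-(2,3,5-tribromo-6-methoxyphenoxy)propan-2-one; 8 2-bromomalonaldehyde
Product: 11 4-bromo-2-(2,3,5-tribromo-6-methoxyphenoxy)phenol, via vinamidinium acetate 9 (not isolated), via aminodienone 10 (not isolated)
Conditions: pyrrolidine (2.1 equiv), AcOH (1.1 equiv), 3 Å MS, EtOH, rt; then 7, NaOEt (3 equiv), EtOH, 0 °C to reflux; then aq. HCl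
Reagents that add atoms: none
Why: Proposed new method: pyrrolidine and acetic acid convert dialdehyde 8, which by itself would rest in base as an unreactive enolate, into vinamidinium cation 9, whose two termini remain electrophilic towards the ethoxide-generated enolate of 7; the aryloxy-bearing α-carbon adds to one terminus and pyrrolidine is expelled to give push–pull dienone 10 (bond C1–C6), after which the methyl-derived dienolate attacks the remaining aminomethine carbon (bond C3–C4) and the second pyrrolidine leaves. The closest known reaction types are the Hill condensation of ketones with sodium nitromalonaldehyde and the [3+3] annulation of ketone enolates with 2-substituted vinamidinium salts, both of which give 4-substituted phenols, while a 2-halomalonaldehyde as the three-carbon partner of an α-aryloxy ketone is untested, although 8 is an established bromine-retaining 1,3-dielectrophile towards amidines in pyrimidine synthesis. Ring A closes in a 6-(enolendo)-exo-trig Mannich-type mode, which can equally be viewed as a disrotatory 6π-electrocyclisation of the trienolate followed by loss of the amine, and the resulting cyclohexadienone should tautomerise at once to the phenoxide of 11. No stereocentre is formed. The selectivity required is carbon over oxygen ring closure: attack through the dienone oxygen only gives a 2-amino-2H-pyran that reopens, whereas closure through carbon is made irreversible by aromatisation, and because the bromine sits on the central carbon of a symmetrical unit either α-carbon of 7 may react first and still place Br at C5, OH at C2 and the aryl ether at C1.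

Step 6
Reactants: 11 4-bromo-2-(2,3,5-tribromo-6-methoxyphenoxy)phenol
Product: 12 2,4-dibromo-6-(2,3,5-tribromo-6-methoxyphenoxy)phenol
Conditions: Br2 (1.05 equiv), AcOH, rt
Reagents that add atoms: bromine, BrBr
Why: Electrophilic aromatic bromination of the ring A phenol should stop at the monobromide, since C3 is the only unsubstituted position ortho or para to the hydroxyl and ring B, an anisole with three bromines and one shielded hydrogen, is far less reactive.

Step 7
Reactants: 12 2,4-dibromo-6-(2,3,5-tribromo-6-methoxyphenoxy)phenol
Product: 13 3,4,6-tribromo-2-(3,5-dibromo-2-hydroxyphenoxy)phenol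
Conditions: BBr3, CH2Cl2, −78 °C to rt; then H2O
Reagents that add atoms: none
Why: Lewis acid cleavage of the aryl methyl ether by BBr3 (complexation at oxygen, then SN2 attack of bromide on the methyl carbon) should remove only the methyl group, because the diaryl ether offers no sp3 carbon for attack and the aryl bromides are inert.

Compound list
1 | 3,5-dibromo-2-hydroxybenzaldehyde (3,5-dibromosalicylaldehyde) | O=Cc1cc(Br)cc(Br)c1O | starting material
2 | 3,5-dibromo-2-methoxybenzaldehyde | COc1c(Br)cc(Br)cc1C=O | intermediate
3 | 3,5-dibromo-2-methoxyphenyl formate (formed in the flask) | COc1c(Br)cc(Br)cc1OC=O | intermediate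
4 | 3,5-dibromo-2-methoxyphenol | COc1c(Br)cc(Br)cc1O | intermediate
5 | 2,3,5-tribromo-6-methoxyphenol | COc1c(Br)cc(Br)c(Br)c1O | intermediate
6 | chloroacetone (1-chloropropan-2-one) | CC(=O)CCl | starting material
7 | 1-(2,3,5-tribromo-6-methoxyphenoxy)propan-2-one | CC(=O)COc1c(OC)c(Br)cc(Br)c1Br | intermediate
8 | 2-bromomalonaldehyde (2-bromopropanedial) | O=CC(Br)C=O | starting material
9 | 1-[(2Z)-2-bromo-3-(pyrrolidin-1-yl)prop-2-en-1-ylidene]pyrrolidin-1-ium acetate (formed in the flask) | Br/C(C=[N+]1CCCC1)=C\N1CCCC1.CC(=O)[O-] | intermediate
10 | (3E,5Z)-5-bromo-6-(pyrrolidin-1-yl)-3-(2,3,5-tribromo-6-methoxyphenoxy)hexa-3,5-dien-2-one (formed in the flask; drawn as the isomer that can close, the geometry being mobile in the push–pull system) | CC(=O)/C(Oc1c(OC)c(Br)cc(Br)c1Br)=C\C(Br)=C\N1CCCC1 | intermediate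
11 | 4-bromo-2-(2,3,5-tribromo-6-methoxyphenoxy)phenol | Oc1ccc(Br)cc1Oc1c(OC)c(Br)cc(Br)c1Br | intermediate
12 | 2,4-dibromo-6-(2,3,5-tribromo-6-methoxyphenoxy)phenol | Oc1c(Br)cc(Br)cc1Oc1c(OC)c(Br)cc(Br)c1Br | intermediate
13 | 3,4,6-tribromo-2-(3,5-dibromo-2-hydroxyphenoxy)phenol (no stereocentre) | Oc1c(Br)cc(Br)cc1Oc1c(O)c(Br)cc(Br)c1Br | target

Total step count: 7. Longest linear sequence: 7 steps (1 to 13); 6 and 8 are bought building blocks that enter at steps 4 and 5.

Steps most likely to fail

Step 5. The annulation may stall after the first condensation, or the ketone may condense with itself faster than the weakly electrophilic three-carbon unit captures it. The fallback gives up the ring construction and forms the diaryl ether bond directly, with known reactions only. It sets out from phenol 5, whose phenoxide (K2CO3, DMAc, 120 °C) should displace fluoride from commercial 4-bromo-2-fluorobenzaldehyde in an SNAr reaction to give 4-bromo-2-(2,3,5-tribromo-6-methoxyphenoxy)benzaldehyde F1. Baeyer–Villiger oxidation with mCPBA in CH2Cl2 then gives 4-bromo-2-(2,3,5-tribromo-6-methoxyphenoxy)phenyl formate F2, and KOH in aqueous methanol releases phenol 11, where the route is rejoined before step 6.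

Step 3. Bromine may be divided between the ortho and the para position of the phenol, or a second bromination may follow. The fallback replaces electrophilic substitution by a directed C–H bromination. It sets out from phenol 4, which dimethylcarbamoyl chloride and K2CO3 in acetonitrile convert into 3,5-dibromo-2-methoxyphenyl dimethylcarbamate F3. Carbamate-directed ortho bromination with NBS, catalytic Pd(OAc)2 and p-toluenesulfonic acid in 1,2-dichloroethane at 70 °C can reach only the one hydrogen next to the carbamate and should give 2,3,5-tribromo-6-methoxyphenyl dimethylcarbamate F4. Hydrolysis with KOH in aqueous ethanol at reflux comes back to phenol 5.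

Step 2. In the peracid adduct, hydride may migrate in place of the aryl group, because the flanked methoxy group is twisted out of conjugation and the ring carries two bromines; this would end at the benzoic acid. The fallback removes the migrating hydrogen. It sets out from aldehyde 2: MeMgBr in THF at −20 °C gives racemic 1-(3,5-dibromo-2-methoxyphenyl)ethanol F5, and Dess–Martin periodinane in CH2Cl2 oxidises it to 1-(3,5-dibromo-2-methoxyphenyl)ethanone F6. In the Baeyer–Villiger oxidation of this ketone (trifluoroperacetic acid from trifluoroacetic anhydride and urea–hydrogen peroxide, Na2HPO4, CH2Cl2) only aryl or methyl can migrate and aryl is preferred, which should give 3,5-dibromo-2-methoxyphenyl acetate F7. KOH in aqueous methanol followed by acidification comes back to phenol 4.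

Further compounds
F1 | step 5 | 4-bromo-2-(2,3,5-tribromo-6-methoxyphenoxy)benzaldehyde | O=Cc1ccc(Br)cc1Oc1c(OC)c(Br)cc(Br)c1Br
F2 | step 5 | 4-bromo-2-(2,3,5-tribromo-6-methoxyphenoxy)phenyl formate | O=COc1ccc(Br)cc1Oc1c(OC)c(Br)cc(Br)c1Br
F3 | step 3 | 3,5-dibromo-2-methoxyphenyl dimethylcarbamate | CN(C)C(=O)Oc1cc(Br)cc(Br)c1OC
F4 | step 3 | 2,3,5-tribromo-6-methoxyphenyl dimethylcarbamate | CN(C)C(=O)Oc1c(OC)c(Br)cc(Br)c1Br
F5 | step 2 | racemic 1-(3,5-dibromo-2-methoxyphenyl)ethanol | CC(O)c1cc(Br)cc(Br)c1OC
F6 | step 2 | 1-(3,5-dibromo-2-methoxyphenyl)ethanone | CC(=O)c1cc(Br)cc(Br)c1OC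
F7 | step 2 | 3,5-dibromo-2-methoxyphenyl acetate | CC(=O)Oc1cc(Br)cc(Br)c1OC
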